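**Retrosynthetic overview**
1. Palisadin B (11) ⇐ hydride delivery to the 2-(bromomethyl) ring oxocarbenium ion 10 (sets C2), made from oxepenone 7 by LiCH2Br addition and silyl trapping.
2. Key disconnection: the acyl C2–O bond of ring B. Lactone 7 ⇐ tertiary alkoxide of Z-hydroxy enoate 6 (translactonization), 6 ⇐ lactol 5 by Z-selective olefination.
3. 5 ⇐ bromolactone 4 ⇐ catalytic enantioselective bromolactonizing cyclization of homogeranic acid 3 (ring A, C–Br, the tertiary C9a–O bond, three stereocentres).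
4. 3 ⇐ geranyl chloride 1 + CO2.
5. Ring order: ring A (cyclohexane, carrying a temporary γ-lactone) first, then ring B (oxepene); both C–O bonds of the ring oxygen come from lactonization events.

Assumption: locants follow 1-benzoxepine numbering of the target (O1, C2–C5, C5a, C6–C9, C9a); in step 2 the catalyst antipode used is the one found to give 4 and not its mirror image.

Step 1
Reactants: 1 geranyl chloride [(2E)-1-chloro-3,7-dimethylocta-2,6-diene]
Product: 3 (3E)-4,8-dimethylnona-3,7-dienoic acid (homogeranic acid), via geranylbarium chloride 2 (not isolated)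
Conditions: activated Ba (from BaI2 + 2 LiC12H10, lithium biphenylide), THF, 23 °C; 1, −78 °C; CO2, −78 → 23 °C; 1 M HCl
Reagents that add atoms: carbon dioxide, O=C=O
Why: Allylic barium reagents keep their E geometry at −78 °C and take up CO2 at the unsubstituted α-carbon (α-selective carboxylation of an allylbarium), giving the linear β,γ-unsaturated acid; no stereocentre is formed.

Step 2
Reactants: 3 (3E)-4,8-dimethylnona-3,7-dienoic acid
Product: 4 (3aS,5S,7aS)-5-bromo-4,4,7a-trimethylhexahydro-1-benzofuran-2(3H)-one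
Conditions: DBDMH (0.6 equiv), (R)-3,3′-(2,4,6-i-Pr3C6H2)2-BINOL-P(=S)NHSO2CF3 (10 mol%), toluene/CH2Cl2 4:1, −78 °C; aq Na2S2O3; recrystallize
Reagents that add atoms: 1,3-dibromo-5,5-dimethylhydantoin (DBDMH), CC1(C)N(Br)C(=O)N(Br)C1=O
Why: Proposed new method: the chiral thiophosphoramide takes Br+ from DBDMH onto sulfur and passes it to one face of the electron-rich terminal Me2C=CH alkene, while its N–H/P=S site hydrogen-bonds the carboxylic acid and the 3,4-alkene is deactivated by the allylic CO2H; the bromiranium ion opens through a chair transition state with anti addition across the E-3,4-alkene and the carboxyl oxygen captures the tertiary cation, so equatorial Br, the ring-fusion H and the C7a–O bond are set together as the trans-fused (3aS,5S,7aS) lactone; the closest known reaction types are the catalytic asymmetric bromonium polyene cyclization of homogeranyl arenes and geranyl phenols with this catalyst class and DBDMH, and the racemic halolactonizing cyclization of homogeranic acid; what is new is carboxylic-acid termination under enantiocontrol.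

Step 3
Reactants: 4 (3aS,5S,7aS)-5-bromo-4,4,7a-trimethylhexahydro-1-benzofuran-2(3H)-one
Product: 5 (3aS,5S,7aS)-5-bromo-4,4,7a-trimethyloctahydro-1-benzofuran-2-ol (anomer mixture)
Conditions: i-Bu2AlH (1.1 equiv), CH2Cl2, −78 °C; aq KNaC4H4O6 (Rochelle salt)
Reagents that add atoms: none
Why: i-Bu2AlH half-reduction of a γ-lactone stops at the aluminium lactolate at −78 °C (lactone-to-lactol reduction); the ring stereocentres and the hindered secondary bromide are untouched and the new hemiacetal centre is inconsequential.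

Step 4
Reactants: 5 (3aS,5S,7aS)-5-bromo-4,4,7a-trimethyloctahydro-1-benzofuran-2-ol
Product: 7 (5aS,7S,9aS)-7-bromo-3,6,6,9a-tetramethyl-5a,6,7,8,9,9a-hexahydro-1-benzoxepin-2(5H)-one, via Z-hydroxy enoate 6 (not isolated)
Conditions: phosphonate (1.3 equiv), KN(SiMe3)2 (1.25 equiv), 18-crown-6 (3 equiv), THF, −78 → −40 °C; then KN(SiMe3)2 (1.2 equiv), dilute to 0.01 M, −40 → 23 °C; AcOH
Reagents that add atoms: ethyl 2-[bis(2,2,2-trifluoroethoxy)phosphoryl]propanoate, CCOC(=O)C(C)P(=O)(OCC(F)(F)F)OCC(F)(F)F
Why: Proposed new method: a one-pot Z-olefination/ring-expanding translactonization that closes ring B at the C2–O bond; the Still–Gennari carbanion olefinates the open hydroxy-aldehyde tautomer of 5 Z-selectively (kinetic oxaphosphetane collapse with K+/18-crown-6), then one equivalent of KN(SiMe3)2 forms the tertiary alkoxide, which the Z-alkene and the trans-diequatorial ring bonds hold next to the ester; acyl substitution expels the less basic ethoxide and converts one anion into lactone plus anion, so high dilution drives it forward, while the competing 5-exo oxa-Michael addition at C4 is reversible and drains into the lactone; no stereocentre is formed and the Z geometry becomes the ring alkene; the closest known reaction types are Still–Gennari olefination of lactols with spontaneous lactonization to 5,6-dihydropyran-2-ones and alkoxide-driven translactonization; what is new is a seven-membered ring closed onto a tertiary alkoxide.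

Step 5
Reactants: 7 (5aS,7S,9aS)-7-bromo-3,6,6,9a-tetramethyl-5a,6,7,8,9,9a-hexahydro-1-benzoxepin-2(5H)-one
Product: 9 {[(5aS,7S,9aS)-7-bromo-2-(bromomethyl)-3,6,6,9a-tetramethyl-2,5,5a,6,7,8,9,9a-octahydro-1-benzoxepin-2-yl]oxy}trimethylsilane (C2 epimer mixture), via lithium hemiketal alkoxide 8 (not isolated)
Conditions: CH2Br2 (2.0 equiv), n-BuLi (1.6 equiv, slow addition), THF/Et2O, −95 → −78 °C; Me3SiCl (4 equiv), −78 → −30 °C; aq NaHCO3
Reagents that add atoms: dibromomethane, BrCBr; chlorotrimethylsilane, C[Si](C)(C)Cl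
Why: Bromomethyllithium made in situ by Br/Li exchange adds 1,2 to the lactone carbonyl (carbenoid addition to an ester under Barbier conditions), and the α-halo tetrahedral alkoxide, stable at −78 °C, is silylated so that the ring stays closed and cannot open to a hydroxy enone; the C2 centre formed here is erased in step 6.

Step 6
Reactants: 9 {[(5aS,7S,9aS)-7-bromo-2-(bromomethyl)-3,6,6,9a-tetramethyl-2,5,5a,6,7,8,9,9a-octahydro-1-benzoxepin-2-yl]oxy}trimethylsilane
Product: 11 palisadin B [(2R,5aS,7S,9aS)-7-bromo-2-(bromomethyl)-3,6,6,9a-tetramethyl-2,5,5a,6,7,8,9,9a-octahydro-1-benzoxepine], via ring oxocarbenium ion 10 (not isolated)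
Conditions: Et3SiH (5 equiv), BF3·OEt2 (2 equiv), CH2Cl2, −78 → −40 °C; aq NaHCO3
Reagents that add atoms: none
Why: BF3 ionizes the silyl ketal to the alkene-conjugated oxocarbenium ion and Et3SiH delivers hydride to C2 from the face opposite the axial C9a methyl, which stands almost perpendicular over the C2=O1 plane, giving (2R) with CH2Br cis to that methyl (silane reduction of a ketal, ionic hydrogenation).

**Compound list**
1 | geranyl chloride, (2E)-1-chloro-3,7-dimethylocta-2,6-diene | CC(C)=CCC/C(C)=C/CCl | starting material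
2 | geranylbarium chloride (not isolated) | CC(C)=CCC/C(C)=C/C[Ba]Cl | intermediate
3 | (3E)-4,8-dimethylnona-3,7-dienoic acid (homogeranic acid) | CC(C)=CCC/C(C)=C/CC(=O)O | intermediate
4 | (3aS,5S,7aS)-5-bromo-4,4,7a-trimethylhexahydro-1-benzofuran-2(3H)-one | O=C1C[C@H]2C(C)(C)[C@@H](Br)CC[C@]2(C)O1 | intermediate
5 | (3aS,5S,7aS)-5-bromo-4,4,7a-trimethyloctahydro-1-benzofuran-2-ol (anomer mixture) | OC1C[C@H]2C(C)(C)[C@@H](Br)CC[C@]2(C)O1 | intermediate
6 | ethyl (2Z)-4-[(1S,3S,6S)-3-bromo-6-hydroxy-2,2,6-trimethylcyclohexyl]-2-methylbut-2-enoate (not isolated; cyclizes as its potassium alkoxide) | CCOC(=O)/C(C)=C\C[C@H]1C(C)(C)[C@@H](Br)CC[C@]1(C)O | intermediate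
7 | (5aS,7S,9aS)-7-bromo-3,6,6,9a-tetramethyl-5a,6,7,8,9,9a-hexahydro-1-benzoxepin-2(5H)-one | CC1=CC[C@H]2C(C)(C)[C@@H](Br)CC[C@]2(C)OC1=O | intermediate
8 | lithium (5aS,7S,9aS)-7-bromo-2-(bromomethyl)-3,6,6,9a-tetramethyl-2,5,5a,6,7,8,9,9a-octahydro-1-benzoxepin-2-olate (not isolated) | CC1=CC[C@H]2C(C)(C)[C@@H](Br)CC[C@]2(C)OC1([O-])CBr.[Li+] | intermediate
9 | {[(5aS,7S,9aS)-7-bromo-2-(bromomethyl)-3,6,6,9a-tetramethyl-2,5,5a,6,7,8,9,9a-octahydro-1-benzoxepin-2-yl]oxy}trimethylsilane (C2 epimer mixture) | CC1=CC[C@H]2C(C)(C)[C@@H](Br)CC[C@]2(C)OC1(O[Si](C)(C)C)CBr | intermediate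
10 | (5aS,7S,9aS)-7-bromo-2-(bromomethyl)-3,6,6,9a-tetramethyl-5,5a,6,7,8,9-hexahydro-9aH-1-benzoxepin-1-ium (not isolated) | CC1=CC[C@H]2C(C)(C)[C@@H](Br)CC[C@]2(C)[O+]=C1CBr | intermediate
11 | palisadin B, (2R,5aS,7S,9aS)-7-bromo-2-(bromomethyl)-3,6,6,9a-tetramethyl-2,5,5a,6,7,8,9,9a-octahydro-1-benzoxepine | CC1=CC[C@H]2C(C)(C)[C@@H](Br)CC[C@]2(C)O[C@H]1CBr | target

**Step count and risks**
Total steps: 6. Longest linear sequence: 6 (fully linear).

The three steps most likely to fail:

Step 2 (proposed new method). The risks are eroded enantiomer ratio through bromonium transfer between alkenes, proton-initiated cyclization by the acidic catalyst, and bromolactonization at the 3,4-alkene. The fallback uses known chemistry, sets out from 3 and comes back at 4. Racemic bromonium-induced cyclization with Et2SBr·SbCl5Br in MeNO2 at −25 °C gives 4 as the racemate, that is, together with its mirror image (3aR,5R,7aR)-5-bromo-4,4,7a-trimethylhexahydro-1-benzofuran-2(3H)-one F1. The enantiomers are separated by preparative supercritical-fluid chromatography on a chiral amylose phase and F1 is discarded.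

Step 4 (proposed new method). The risks are slow opening of the lactol, 5-exo oxa-Michael closure to a tetrahydrofuran, and incomplete lactonization. The fallback uses known chemistry, sets out from 5 and comes back at 7. Wittig methylenation of 5 (Ph3P=CH2 from Ph3PCH3Br and KOt-Bu, THF) gives the allyl carbinol (1S,2S,4S)-4-bromo-1,3,3-trimethyl-2-(prop-2-en-1-yl)cyclohexan-1-ol F2. Its lithium alkoxide (n-BuLi, THF, −78 °C) is acylated with methacryloyl chloride to (1S,2S,4S)-4-bromo-1,3,3-trimethyl-2-(prop-2-en-1-yl)cyclohexyl 2-methylprop-2-enoate F3. Ring-closing metathesis (second-generation Hoveyda–Grubbs catalyst, RuCl2(=CH-2-i-PrOC6H4)(H2IMes), toluene, 80 °C) then forms the trisubstituted ring alkene and gives 7.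

Step 5. The risks are the short lifetime of LiCH2Br against a hindered α-branched tert-alkyl ester carbonyl, competing n-BuLi addition, and ring opening of the adduct before silylation. The fallback sets out from 7 and comes back at 11, so it also bypasses step 6. Petasis methylenation (Cp2TiMe2, toluene, 70 °C) gives the dienol ether (5aS,7S,9aS)-7-bromo-3,6,6,9a-tetramethyl-2-methylidene-2,5,5a,6,7,8,9,9a-octahydro-1-benzoxepine F4. Hydroboration with 9-BBN-H places boron on the terminal carbon and hydrogen on C2 from the face opposite the angular methyl, giving 9-{[(2S,5aS,7S,9aS)-7-bromo-3,6,6,9a-tetramethyl-2,5,5a,6,7,8,9,9a-octahydro-1-benzoxepin-2-yl]methyl}-9-borabicyclo[3.3.1]nonane F5 (2S only by priority rules; same spatial arrangement as in 11). Oxidation (NaBO3, THF/H2O) gives [(2R,5aS,7S,9aS)-7-bromo-3,6,6,9a-tetramethyl-2,5,5a,6,7,8,9,9a-octahydro-1-benzoxepin-2-yl]methanol F6, and Appel bromination (CBr4, PPh3, CH2Cl2, 0 °C) gives 11.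

Further compounds
F1 | step 2 | (3aR,5R,7aR)-5-bromo-4,4,7a-trimethylhexahydro-1-benzofuran-2(3H)-one | O=C1C[C@@H]2C(C)(C)[C@H](Br)CC[C@@]2(C)O1
F2 | step 4 | (1S,2S,4S)-4-bromo-1,3,3-trimethyl-2-(prop-2-en-1-yl)cyclohexan-1-ol | C=CC[C@H]1C(C)(C)[C@@H](Br)CC[C@]1(C)O
F3 | step 4 | (1S,2S,4S)-4-bromo-1,3,3-trimethyl-2-(prop-2-en-1-yl)cyclohexyl 2-methylprop-2-enoate | C=CC[C@H]1C(C)(C)[C@@H](Br)CC[C@]1(C)OC(=O)C(C)=C
F4 | step 5 | (5aS,7S,9aS)-7-bromo-3,6,6,9a-tetramethyl-2-methylidene-2,5,5a,6,7,8,9,9a-octahydro-1-benzoxepine | CC1=CC[C@H]2C(C)(C)[C@@H](Br)CC[C@]2(C)OC1=C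
F5 | step 5 | 9-{[(2S,5aS,7S,9aS)-7-bromo-3,6,6,9a-tetramethyl-2,5,5a,6,7,8,9,9a-octahydro-1-benzoxepin-2-yl]methyl}-9-borabicyclo[3.3.1]nonane | CC1=CC[C@H]2C(C)(C)[C@@H](Br)CC[C@]2(C)O[C@H]1CB1C2CCCC1CCC2
F6 | step 5 | [(2R,5aS,7S,9aS)-7-bromo-3,6,6,9a-tetramethyl-2,5,5a,6,7,8,9,9a-octahydro-1-benzoxepin-2-yl]methanol | CC1=CC[C@H]2C(C)(C)[C@@H](Br)CC[C@]2(C)O[C@H]1CO
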